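Its constants are assumed; what happens was integrated by code.

The easy step comes first: free catalyst opens the substrate and comes back unchanged. Second catalyst then takes up the open intermediate, and the reagent turns that catalyst intermediate into product and releases the second catalyst.

    substrate + free catalyst → free catalyst + open intermediate (k1 = 18 M⁻¹ s⁻¹)
    second catalyst + open intermediate ⇌ catalyst intermediate (K2 = 0.33 M⁻¹, k2 = 120 M⁻¹ s⁻¹)
    reagent + catalyst intermediate → second catalyst + product (k3 = 30 M⁻¹ s⁻¹)

substrate 0.10 M (fed, over 15 s); reagent 0.110 M; free catalyst 0.16 mM; second catalyst 2.5 mM; time 30 h

- the reaction counts as stopped when no species that holds the substrate changes by six tenths of a point or more over the second half of the time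
- run time (flask): 30 h

- why nothing more happens at 30 h, or that something still does (all of the substrate has reacted / forward and back rates have come level / it is still moving / the reagent has run out first / no working catalyst is left)
- how much product there is at 30 h, in percent of the substrate charged

*What do you count in this flask?* Turns of the second catalyst, since each turn spends one reagent and makes one product. The substrate asks for 40.0 turns of each second catalyst. The reagent pays for 44.0; I call these the paid turns, the reagent charge divided by the second catalyst charge. Paid turns stand above the need, so in this flask the substrate is the limiting reagent.

*Does the opening hold anything up?* No: its half-life by that step alone, with the free catalyst as charged, is 0.067 h, far shorter than the run.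

*Can the turns get done through the catalyst intermediate?* Its back reaction, at 364 s⁻¹, is much faster than its use by the reagent as charged, at 3.30 s⁻¹. So I reckon it in equilibrium, at 8.2 × 10⁻⁴ of the open intermediate with the second catalyst as charged.

*And the last turns, when the reagent is down to its surplus?* That surplus is 0.0100 M, which by my estimate halves the open intermediate every 0.778 h, and the run holds 38.6 such half-lives. I commit to 100% product, with the substrate used up and 9.09% of the reagent unspent.

The forecast gives all of the substrate has reacted and 100%, on the ground that “Step 3 is irreversible and nothing kills the catalysts”.

The simulation gives all of the substrate has reacted and 100% product. Of its 44.0 paid turns this flask used 40.0, and at 30.0 h it holds 9.1% of its reagent. The neighbour flask charged with 0.028 M of reagent has 11.2 paid turns against the same need, enough for 28.0% of the substrate charged. At 30.0 h that neighbour stands at 28.0% product, with 0% of its reagent left and 71.9% of the substrate waiting as open intermediate.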